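**Retrosynthetic overview**

1. Feature: the C4 gem-dimethyl carbon sits next to the C5 ring-fusion methine, and the C8 methyl next to C9–C10 in ring B. Isopropenyl, C5, the ring methyl and the ketone of (R)-carvone map onto C4, C5, the C8 methyl and C9, so carvone is ring B.
2. Key disconnection C3–C4 (ring A): cation–olefin annulation of 6-(2-chloroallyl)-6-methylcarvone, itself made by two enolate alkylations at the future C10.
3. C11 comes from methylenation of the C9 ketone and hydroboration (sets C9); the C8 tertiary alcohol comes from oxymercuration of the C7 alkene.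
4. Ring C is brought in preformed from (R)-4-silyloxycyclopentenone: C11–C12 by chelation-controlled alkenyl addition to the C11 aldehyde, then C16–Cl with C11=C12 by allylic chlorosulfite transposition, then oxidation to the chloro-1,3-dione.
5. Ring order: B (chiral pool), A (step 3), C (attached in step 15).

Key step: step 3

Remark: drimane numbering is used for C1–C11; the ring C carbons are called C12 (ylidene carbon), C13 (enol carbon), C14, C15 (ketone) and C16 (CHCl). The target is one enol tautomer of a 4-chloro-5-ylidenecyclopentane-1,3-dione, and the diketone formed in the last step is assumed to settle into the drawn tautomer.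

**Route**

Step 1
Reactants: 1 (R)-(−)-carvone; 2 iodomethane
Product: 3 (5R)-2,6-dimethyl-5-(prop-1-en-2-yl)cyclohex-2-en-1-one (6-methylcarvone, C6 epimers)
Conditions: LiN(iPr)2, THF, −78 °C; MeI, −78 to 0 °C
Reagents that add atoms: iodomethane 2, CI
Why: Kinetic α′-deprotonation at C6 and SN2 methylation of the cross-conjugated lithium enolate (enolate alkylation); the C6 epimer mixture is irrelevant because C6 is planarised again in step 2.

Step 2
Reactants: 3 6-methylcarvone; 4 2,3-dichloropropene
Product: 5 (5S,6S)-6-(2-chloroprop-2-en-1-yl)-2,6-dimethyl-5-(prop-1-en-2-yl)cyclohex-2-en-1-one (chloroallyl trans to isopropenyl, methyl cis to it)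
Conditions: LiN(iPr)2, THF, −78 °C; 2,3-dichloropropene, DMPU, Bu4NI (cat.), −78 °C to rt
Reagents that add atoms: 2,3-dichloropropene 4, C=C(Cl)CCl
Why: Second α′-enolate alkylation, in which the allylic chloride should enter anti to the neighbouring isopropenyl group, fixing the future C10 with its methyl cis to isopropenyl.

Step 3
Reactants: 5 6-(2-chloroallyl)-6-methylcarvone
Product: 7 11-nordrim-7-ene-2,9-dione (trans-decalin; 5α-H; 10β-methyl), via C2 chloro formate 6 (not isolated)
Conditions: HCO2H (98%), 50 °C; then H2O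
Reagents that add atoms: formic acid, O=CO (its oxygen becomes the C2 ketone oxygen)
Why: Formic acid protonates the 1,1-disubstituted isopropenyl alkene at its CH2 terminus to give the tertiary C4 cation (this creates the second C4 methyl); the terminal carbon of the 2-chloroallyl group attacks it to form C3–C4, and the α-chloro cation at C2 is trapped by formate and hydrolysed to the ketone. The closest known reaction type is the chloro-olefin annulation, a tertiary cation–vinyl chloride cyclisation that delivers a cyclohexanone. Ring A closes in the 6-endo mode with respect to the vinyl chloride, through a chair in which the C5 and C10 arms are both equatorial. No stereocentre is created: C5 comes from carvone and C10 from step 2, and their trans arrangement can only give the trans-fused decalin. The step needs regioselectivity (attack through the terminal carbon, secured by chlorine, which stabilises the cation only at C2) and chemoselectivity (the electron-poor enone is not engaged), and ring closure must outrun proton loss or a 1,2-hydride shift from C5.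

Step 4
Reactants: 7 11-nordrim-7-ene-2,9-dione
Product: 8 C2 p-toluenesulfonylhydrazone of 7
Conditions: TsNHNH2 (1.05 equiv), EtOH, rt
Reagents that add atoms: p-toluenesulfonyl hydrazide, Cc1ccc(cc1)S(=O)(=O)NN
Why: Hydrazone condensation, which should be selective because the ring A ketone is flanked by two CH2 groups whereas the C9 carbonyl is conjugated, α-methylated and next to the quaternary C10.

Step 5
Reactants: 8 C2 tosylhydrazone
Product: 10 11-nordrim-7-en-9-one, via boryl tosylhydrazide 9 (not isolated)
Conditions: catecholborane, CHCl3, 0 °C; then NaOAc·3H2O, reflux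
Reagents that add atoms: none
Why: Reductive deoxygenation of a tosylhydrazone: catecholborane adds hydride to C=N, acetate triggers loss of sulfinate, and the diazene loses N2 to leave CH2 at C2, while the cyclic s-trans enone is not reduced by this borane.

Step 6
Reactants: 10 11-nordrim-7-en-9-one; 11 methyltriphenylphosphonium bromide
Product: 12 drima-7,9(11)-diene
Conditions: Ph3PCH3Br, KOtBu, toluene, 90 °C
Reagents that add atoms: methyltriphenylphosphonium bromide 11, C[P+](c1ccccc1)(c1ccccc1)c1ccccc1.[Br-]
Why: Wittig methylenation in the hot toluene/KOtBu variant used for hindered ketones; the enone has no α′ hydrogen, so only reversible γ-deprotonation can compete.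

Step 7
Reactants: 12 drima-7,9(11)-diene
Product: 14 drim-7-en-11-ol (drimenol; 9α-H), via B-drimenyl-9-BBN 13 (not isolated)
Conditions: 9-BBN, THF, 0 °C to rt; then NaOH, H2O2, 0 °C
Reagents that add atoms: hydrogen peroxide, OO
Why: Hydroboration–oxidation: boron adds to the terminal carbon of the exocyclic 1,1-disubstituted alkene and hydrogen is delivered to C9 from the α face, away from the axial C10 methyl, so C11 becomes the equatorial 9β substituent and the trisubstituted C7=C8 alkene is left.

Step 8
Reactants: 14 drimenol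
Product: 16 drimane-8β,11-diol (8β-OH axial; 8α-methyl), via 7α-acetoxymercurio diol 15 (not isolated)
Conditions: Hg(OAc)2, THF/H2O, rt; then NaBH4, aq. NaOH, 0 °C
Reagents that add atoms: water, O
Why: Oxymercuration–demercuration: the mercurinium ion forms on the less hindered α face and water opens it at the tertiary C8 in the trans-diaxial sense, giving the axial 8β-hydroxyl and equatorial 8α-methyl, after which NaBH4 replaces mercury at C7 by hydrogen.

Step 9
Reactants: 16 drimane-8β,11-diol
Product: 17 11-(triethylsilyloxy)driman-8β-ol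
Conditions: Et3SiCl, imidazole, CH2Cl2, 0 °C
Reagents that add atoms: chlorotriethylsilane, CC[Si](Cl)(CC)CC
Why: Silylation, selective for the primary alcohol because the axial tertiary C8 hydroxyl is too hindered for a trialkylsilyl chloride at 0 °C.

Step 10
Reactants: 17 11-(triethylsilyloxy)driman-8β-ol
Product: 18 8β-(methoxymethoxy)-11-(triethylsilyloxy)drimane
Conditions: MeOCH2Cl, iPr2NEt, Bu4NI (cat.), CH2Cl2, 40 °C
Reagents that add atoms: chloromethyl methyl ether, COCCl
Why: Alkoxymethylation of the tertiary alcohol with a small, highly reactive chloromethyl ether under amine base; the acetal oxygen is needed in step 15 as a chelating group.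

Step 11
Reactants: 18 8β-(methoxymethoxy)-11-(triethylsilyloxy)drimane
Product: 19 8β-(methoxymethoxy)driman-11-al
Conditions: (COCl)2, DMSO, CH2Cl2, −78 to −40 °C; iPr2NEt, −78 to −20 °C
Reagents that add atoms: none
Why: Swern oxidation applied directly to the primary triethylsilyl ether: the chlorosulfonium salt cleaves the unhindered Si–O bond and the hindered amine collapses the alkoxysulfonium salt to the aldehyde, the cold conditions being chosen to avoid β-elimination of the acetal oxygen.

Step 12
Reactants: 20 (R)-4-(tert-butyldimethylsilyloxy)cyclopent-2-en-1-one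
Product: 21 (R)-4-(tert-butyldimethylsilyloxy)-2-iodocyclopent-2-en-1-one
Conditions: I2, pyridine, CH2Cl2, 0 °C to rt
Reagents that add atoms: iodine, II
Why: α-Iodination of an enone by conjugate addition of pyridine, iodination of the enolate and elimination; the silyloxy stereocentre is not involved.

Step 13
Reactants: 21 (R)-4-(tert-butyldimethylsilyloxy)-2-iodocyclopent-2-en-1-one
Product: 22 (1S,4R)-4-(tert-butyldimethylsilyloxy)-2-iodocyclopent-2-en-1-ol (cis)
Conditions: NaBH4, CeCl3·7H2O, MeOH, −78 °C
Reagents that add atoms: none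
Why: Luche 1,2-reduction, in which hydride adds to the carbonyl face opposite the silyloxy group and so gives the cis-1,4 arrangement of the two oxygens.

Step 14
Reactants: 22 cis iodo alcohol
Product: 23 (1S,4R)-1,4-bis(tert-butyldimethylsilyloxy)-2-iodocyclopent-2-ene
Conditions: tBuMe2SiCl, imidazole, DMF, rt
Reagents that add atoms: tert-butylchlorodimethylsilane, CC(C)(C)[Si](C)(C)Cl
Why: Silylation of the secondary allylic alcohol.

Step 15
Reactants: 23 bis-silyloxy iodocyclopentene; 19 8β-(methoxymethoxy)driman-11-al
Product: 26 (11R)-11-[(3R,5S)-3,5-bis(tert-butyldimethylsilyloxy)cyclopent-1-en-1-yl]-8β-(methoxymethoxy)driman-11-ol, via alkenyllithium 24 (not isolated), via alkenylmagnesium bromide 25 (not isolated)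
Conditions: 23, t-BuLi (2 equiv), Et2O, −78 °C; MgBr2·OEt2, −78 to 0 °C; then 19 and MgBr2·OEt2 in CH2Cl2, −78 to −30 °C
Reagents that add atoms: none
Why: Iodine–lithium exchange, transmetallation and chelation-controlled 1,2-addition: magnesium bridges the aldehyde oxygen and the C8 acetal oxygen in a six-membered chelate, and the alkenyl group adds on the side of the C9 hydrogen, away from C10, which should give the 11R carbinol.

Step 16
Reactants: 26 (11R) allylic alcohol
Product: 28 (11E)-11-[(2R,3R,5S)-3,5-bis(tert-butyldimethylsilyloxy)-2-chlorocyclopentylidene]-8β-(methoxymethoxy)drimane, via C11 chlorosulfite 27 (not isolated)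
Conditions: SOCl2, propylene oxide, Et2O, −40 to 0 °C
Reagents that add atoms: thionyl chloride, O=S(Cl)Cl
Why: Allylic chlorosulfite rearrangement (SNi′) through a six-membered cyclic transition state: chlorine is delivered to C16 on the side of the departing oxygen and on the ring face opposite the two silyloxy groups (C16 becomes R), and with the 11R configuration this holds C9 on the C13 side, so C11=C12 should form with C9 cis to C13; the β-oxygens disfavour a free allyl cation and the epoxide removes HCl.

Step 17
Reactants: 28 allylic chloride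
Product: 30 (11E)-11-[(2R,3R,5S)-3,5-bis(tert-butyldimethylsilyloxy)-2-chlorocyclopentylidene]driman-8β-ol, via bromomethyl ether 29 (not isolated)
Conditions: Me2BBr, CH2Cl2, −78 °C; then aq. NaHCO3, THF
Reagents that add atoms: none
Why: Acetal cleavage with a bromoborane: boron complexes the methoxy oxygen, bromide gives the bromomethyl ether, and bicarbonate hydrolyses it to the tertiary alcohol at a temperature at which the silyl ethers and the allylic chloride should survive.

Step 18
Reactants: 30 bis-silyl ether
Product: 31 (11E)-11-[(2R,3R,5S)-2-chloro-3,5-dihydroxycyclopentylidene]driman-8β-ol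
Conditions: HF·pyridine, pyridine, THF, 0 °C to rt
Reagents that add atoms: none
Why: Fluoride-mediated desilylation under buffered acidic conditions, chosen over basic fluoride because the alkoxide of the trans chlorohydrin would close to an epoxide.

Step 19
Reactants: 31 chloro triol
Product: 33 (4E,5R)-5-chloro-3-hydroxy-4-(8β-hydroxydriman-11-ylidene)cyclopent-2-en-1-one (target), via diketo tautomer 32 (not isolated)
Conditions: Dess–Martin periodinane, CH2Cl2, 0 °C to rt
Reagents that add atoms: none
Why: Dess–Martin oxidation of both secondary alcohols (the tertiary C8 hydroxyl is inert), after which the 1,3-diketone enolises to the conjugated hydroxy-enone; the neutral, cold conditions should leave the C16 chloride and the alkene geometry untouched.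

**Compound list**

1 | (R)-(−)-carvone | CC1=CC[C@H](CC1=O)C(C)=C | starting material
2 | iodomethane | CI | starting material
3 | 6-methylcarvone (C6 epimers) | CC1=CC[C@H](C(C)C1=O)C(C)=C | intermediate
4 | 2,3-dichloropropene | ClCC(Cl)=C | starting material
5 | (5S,6S)-6-(2-chloroallyl)-6-methylcarvone | C=C(Cl)C[C@]1(C)C(=O)C(C)=CC[C@H]1C(C)=C | intermediate
6 | 2-chloro-2-formyloxy-11-nordrim-7-en-9-one | CC1(C)CC(Cl)(OC=O)C[C@]2(C)C(=O)C(C)=CC[C@@H]12 | intermediate (not isolated)
7 | 11-nordrim-7-ene-2,9-dione | CC1(C)CC(=O)C[C@]2(C)C(=O)C(C)=CC[C@@H]12 | intermediate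
8 | C2 tosylhydrazone of 7 | CC1(C)CC(=NNS(=O)(=O)c3ccc(C)cc3)C[C@]2(C)C(=O)C(C)=CC[C@@H]12 | intermediate
9 | C2 N-(1,3,2-benzodioxaborol-2-yl)-N′-tosylhydrazine | CC1(C)CC(N(NS(=O)(=O)c3ccc(C)cc3)B3Oc4ccccc4O3)C[C@]2(C)C(=O)C(C)=CC[C@@H]12 | intermediate (not isolated)
10 | 11-nordrim-7-en-9-one | CC1(C)CCC[C@]2(C)C(=O)C(C)=CC[C@@H]12 | intermediate
11 | methyltriphenylphosphonium bromide | C[P+](c1ccccc1)(c1ccccc1)c1ccccc1.[Br-] | starting material
12 | drima-7,9(11)-diene | CC1(C)CCC[C@]2(C)C(=C)C(C)=CC[C@@H]12 | intermediate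
13 | B-(drim-7-en-11-yl)-9-borabicyclo[3.3.1]nonane | CC1(C)CCC[C@]2(C)[C@@H](CB3C4CCCC3CCC4)C(C)=CC[C@@H]12 | intermediate (not isolated)
14 | drim-7-en-11-ol (drimenol) | CC1(C)CCC[C@]2(C)[C@@H](CO)C(C)=CC[C@@H]12 | intermediate
15 | 7α-(acetoxymercurio)drimane-8β,11-diol | CC1(C)CCC[C@]2(C)[C@@H](CO)[C@@](C)(O)[C@H]([Hg]OC(C)=O)C[C@@H]12 | intermediate (not isolated)
16 | drimane-8β,11-diol | CC1(C)CCC[C@]2(C)[C@@H](CO)[C@@](C)(O)CC[C@@H]12 | intermediate
17 | 11-(triethylsilyloxy)driman-8β-ol | CC1(C)CCC[C@]2(C)[C@@H](CO[Si](CC)(CC)CC)[C@@](C)(O)CC[C@@H]12 | intermediate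
18 | 8β-(methoxymethoxy)-11-(triethylsilyloxy)drimane | CC1(C)CCC[C@]2(C)[C@@H](CO[Si](CC)(CC)CC)[C@@](C)(OCOC)CC[C@@H]12 | intermediate
19 | 8β-(methoxymethoxy)driman-11-al | CC1(C)CCC[C@]2(C)[C@@H](C=O)[C@@](C)(OCOC)CC[C@@H]12 | intermediate
20 | (R)-4-(tert-butyldimethylsilyloxy)cyclopent-2-en-1-one | O=C1C=C[C@H](O[Si](C)(C)C(C)(C)C)C1 | starting material
21 | (R)-4-(tert-butyldimethylsilyloxy)-2-iodocyclopent-2-en-1-one | IC1=C[C@H](O[Si](C)(C)C(C)(C)C)CC1=O | intermediate
22 | (1S,4R)-4-(tert-butyldimethylsilyloxy)-2-iodocyclopent-2-en-1-ol | IC1=C[C@H](O[Si](C)(C)C(C)(C)C)C[C@@H]1O | intermediate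
23 | (1S,4R)-1,4-bis(tert-butyldimethylsilyloxy)-2-iodocyclopent-2-ene | IC1=C[C@H](O[Si](C)(C)C(C)(C)C)C[C@@H]1O[Si](C)(C)C(C)(C)C | intermediate
24 | alkenyllithium from 23 | [Li]C1=C[C@H](O[Si](C)(C)C(C)(C)C)C[C@@H]1O[Si](C)(C)C(C)(C)C | intermediate (not isolated)
25 | alkenylmagnesium bromide from 23 | Br[Mg]C1=C[C@H](O[Si](C)(C)C(C)(C)C)C[C@@H]1O[Si](C)(C)C(C)(C)C | intermediate (not isolated)
26 | (11R) allylic alcohol | CC1(C)CCC[C@]2(C)[C@@H]([C@@H](O)C3=C[C@H](O[Si](C)(C)C(C)(C)C)C[C@@H]3O[Si](C)(C)C(C)(C)C)[C@@](C)(OCOC)CC[C@@H]12 | intermediate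
27 | C11 chlorosulfite of 26 | CC1(C)CCC[C@]2(C)[C@@H]([C@@H](OS(Cl)=O)C3=C[C@H](O[Si](C)(C)C(C)(C)C)C[C@@H]3O[Si](C)(C)C(C)(C)C)[C@@](C)(OCOC)CC[C@@H]12 | intermediate (not isolated)
28 | (11E,16R) allylic chloride, 8-O-methoxymethyl | CC1(C)CCC[C@]2(C)[C@@H](/C=C3\[C@@H](O[Si](C)(C)C(C)(C)C)C[C@@H](O[Si](C)(C)C(C)(C)C)[C@@H]3Cl)[C@@](C)(OCOC)CC[C@@H]12 | intermediate
29 | 8-O-bromomethyl ether of 30 | CC1(C)CCC[C@]2(C)[C@@H](/C=C3\[C@@H](O[Si](C)(C)C(C)(C)C)C[C@@H](O[Si](C)(C)C(C)(C)C)[C@@H]3Cl)[C@@](C)(OCBr)CC[C@@H]12 | intermediate (not isolated)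
30 | allylic chloride, 8β-ol | CC1(C)CCC[C@]2(C)[C@@H](/C=C3\[C@@H](O[Si](C)(C)C(C)(C)C)C[C@@H](O[Si](C)(C)C(C)(C)C)[C@@H]3Cl)[C@@](C)(O)CC[C@@H]12 | intermediate
31 | chloro triol | CC1(C)CCC[C@]2(C)[C@@H](/C=C3\[C@@H](O)C[C@@H](O)[C@@H]3Cl)[C@@](C)(O)CC[C@@H]12 | intermediate
32 | (4R,5E)-4-chloro-5-(8β-hydroxydriman-11-ylidene)cyclopentane-1,3-dione | CC1(C)CCC[C@]2(C)[C@@H](/C=C3\C(=O)CC(=O)[C@@H]3Cl)[C@@](C)(O)CC[C@@H]12 | intermediate (not isolated)
33 | CNP0279879.2 | CC1(C)CCC[C@]2(C)[C@@H](/C=C3\C(O)=CC(=O)[C@@H]3Cl)[C@@](C)(O)CC[C@@H]12 | target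

**Step count**

Total: 19 steps (16 in the main line, 3 for the ring C building block). Longest linear sequence: 16 steps (steps 1–11 and 15–19).

**Steps most likely to fail**

1. Step 3. The tertiary cation may lose a proton to the isopropylidene isomer, or suffer a 1,2-hydride shift from C5 that erases the C5 configuration, before the weakly nucleophilic vinyl chloride closes the ring. The fallback sets out from 3 and comes back at 7. Hydrochlorination of the isopropenyl group of 3 (HCl, CH2Cl2, −40 °C) should give the tertiary chloride F1. Alkylation of its lithium enolate with 3-chloro-2-(trimethylsilylmethyl)prop-1-ene, again anti to the C5 substituent, should give the allylsilane F2. Ionisation of the tertiary chloride with TiCl4 (CH2Cl2, −78 °C) lets the much more nucleophilic allylsilane close ring A with loss of silicon, giving the C2-methylene bicycle F3. Ozone (CH2Cl2/MeOH, −78 °C; Me2S) should cleave its electron-rich exocyclic alkene in preference to the enone and give 7.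

2. Step 15. The hindered aldehyde may be enolised by the alkenylmagnesium reagent with loss of the β-acetal oxygen, or chelation may be incomplete so that facial selectivity at C11 is poor. The fallback sets out from 19 and 23 and comes back at 26. A Nozaki–Hiyama–Kishi coupling (CrCl2, NiCl2 cat., DMF, rt) is not basic and should give 26 together with its C11 epimer F4. The mixture is oxidised with Dess–Martin periodinane to the single enone F5. Reduction with the bulky, non-chelating LiBH(s-Bu)3 (THF, −78 °C) should go through the open transition state, anti to C8 and from the side of the C9 hydrogen, and give 26.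

3. Step 16. The chlorosulfite may ionise to an allyl cation instead of collapsing in the cyclic mode, which would lose the syn delivery and the alkene geometry or lead to elimination, and the HCl formed may strip the silyl and acetal groups. The fallback sets out from 26 and comes back at 28. A 1,3-transposition with catalytic Ph3SiOReO3 (Et2O, −50 °C), a suprafacial [3,3] shift of the perrhenate ester through the same chair and on the same ring face, should give the transposed allylic alcohol F6 (C16 hydroxyl anti to the silyloxy groups, C9 cis to C13). Two SN2 displacements then install chlorine with net retention: Appel bromination (CBr4, PPh3, CH2Cl2, 0 °C) to the inverted bromide F7, then LiCl (DMF, rt) to 28.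

**Further compounds**

F1 | step 3 | (5R)-5-(2-chloropropan-2-yl)-2,6-dimethylcyclohex-2-en-1-one (C6 epimers) | CC1=CC[C@H](C(C)C1=O)C(C)(C)Cl
F2 | step 3 | 5-(2-chloropropan-2-yl)-2,6-dimethyl-6-[2-(trimethylsilylmethyl)prop-2-en-1-yl]cyclohex-2-en-1-one (allyl arm trans to the C5 substituent) | C=C(C[Si](C)(C)C)C[C@]1(C)C(=O)C(C)=CC[C@H]1C(C)(C)Cl
F3 | step 3 | 2-methylene-11-nordrim-7-en-9-one | CC1(C)CC(=C)C[C@]2(C)C(=O)C(C)=CC[C@@H]12
F4 | step 15 | (11S) epimer of 26 | CC1(C)CCC[C@]2(C)[C@@H]([C@H](O)C3=C[C@H](O[Si](C)(C)C(C)(C)C)C[C@@H]3O[Si](C)(C)C(C)(C)C)[C@@](C)(OCOC)CC[C@@H]12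
F5 | step 15 | C11 ketone (enone) corresponding to 26 | CC1(C)CCC[C@]2(C)[C@@H](C(=O)C3=C[C@H](O[Si](C)(C)C(C)(C)C)C[C@@H]3O[Si](C)(C)C(C)(C)C)[C@@](C)(OCOC)CC[C@@H]12
F6 | step 16 | (11Z) C16 allylic alcohol, hydroxyl anti to the silyloxy groups | CC1(C)CCC[C@]2(C)[C@@H](/C=C3\[C@@H](O[Si](C)(C)C(C)(C)C)C[C@@H](O[Si](C)(C)C(C)(C)C)[C@@H]3O)[C@@](C)(OCOC)CC[C@@H]12
F7 | step 16 | (11E) C16 bromide, C16 inverted relative to 28 | CC1(C)CCC[C@]2(C)[C@@H](/C=C3\[C@@H](O[Si](C)(C)C(C)(C)C)C[C@@H](O[Si](C)(C)C(C)(C)C)[C@H]3Br)[C@@](C)(OCOC)CC[C@@H]12
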